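## Retrosynthetic overview

1. The last operation is global hydrogenolysis (19 benzyl groups, 4 aryl bromides). The last C–C bond made is the upper C4–C6 interflavan bond.
2. The lower two units have bought rings: (−)-epicatechin as an 8-bromo-4-alkoxy-3-O-gallate electrophile and (+)-catechin as the C8 nucleophile. Bromine caps then leave C6 of the middle unit as the only free phloroglucinol-type CH.
3. The upper unit comes from (+)-catechin again. Its ring C is contracted by a Wolff rearrangement that cuts C2–C3 and keeps C2. This gives a 2-aryl-2,3-dihydrobenzofuran in which C2 is bonded to C4 and C3 is an exocyclic formyl carbon.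
4. In the key step galloyl chloride acylates the formyl oxygen, C2 slides from C4 to C3 (five- to six-membered ring), and C6 of the dimer takes up the resulting C4 cation. Ring C, the gallate, C3, C4 and the 4→6 bond all arise in one flask.
5. The enabling feature lies in ring C. C4 is benzylic to ring A, which carries oxygen at C5, C7 and C8a and holds the cation. C2 carries O1 and ring B, which makes it an excellent migrating carbon. C3 between them carries only the ester oxygen.

Key step: step 15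

Assumption: 1, 4 and 8 are taken as commercial. Flavan numbering (O1, C2, C3, C4, C4a, C8a) is kept for these atoms in the dihydrobenzofurans as well, wherever the mechanism is discussed.

## Route

Step 1
Reactants: 1 (+)-catechin
Product: 2 5,7,3',4'-tetra-O-benzyl-(+)-catechin
Conditions: BnBr, K2CO3, DMF, −10 °C to rt
Reagents that add atoms: benzyl bromide BrCc1ccccc1
Why: Williamson etherification of the four phenols, which are far more acidic than the 3-OH, so the secondary alcohol stays free and no stereocentre is touched.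

Step 2
Reactants: 2 5,7,3',4'-tetra-O-benzyl-(+)-catechin
Product: 3 3,5,7,3',4'-penta-O-benzyl-(+)-catechin
Conditions: NaH, BnBr, DMF, 0 °C to rt
Reagents that add atoms: benzyl bromide BrCc1ccccc1
Why: Williamson etherification of the remaining alkoxide, which keeps O3 of the future bottom unit out of all later cation and acyl chemistry and is removed in the final hydrogenolysis.

Step 3
Reactants: 4 (−)-epicatechin
Product: 5 5,7,3',4'-tetra-O-benzyl-(−)-epicatechin
Conditions: BnBr, K2CO3, DMF, −10 °C to rt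
Reagents that add atoms: benzyl bromide BrCc1ccccc1
Why: Williamson etherification of the phenols only, run cold so that C2 is not epimerised.

Step 4
Reactants: 5 5,7,3',4'-tetra-O-benzyl-(−)-epicatechin
Product: 6 5,7,3',4'-tetra-O-benzyl-4β-(2-ethoxyethoxy)epicatechin
Conditions: DDQ, 2-ethoxyethanol, CH2Cl2, rt
Reagents that add atoms: 2-ethoxyethanol CCOCCO
Why: DDQ abstracts hydride from benzylic C4 (oxidative C–H etherification) and the alcohol attacks the ring-A-stabilised cation anti to the axial 3-OH, which sets C4 as 4β.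

Step 5
Reactants: 6 5,7,3',4'-tetra-O-benzyl-4β-(2-ethoxyethoxy)epicatechin
Product: 7 8-bromo-5,7,3',4'-tetra-O-benzyl-4β-(2-ethoxyethoxy)epicatechin
Conditions: NBS (1.0 equiv), CH2Cl2, −78 to 0 °C
Reagents that add atoms: N-bromosuccinimide O=C1CCC(=O)N1Br
Why: Electrophilic aromatic bromination goes to C8, the less hindered of the two activated ring A positions, and the cap later blocks self-condensation and 4→8 attack on this unit.

Step 6
Reactants: 7 8-bromo-5,7,3',4'-tetra-O-benzyl-4β-(2-ethoxyethoxy)epicatechin; 8 3,4,5-tris(benzyloxy)benzoic acid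
Product: 9 8-bromo-5,7,3',4'-tetra-O-benzyl-4β-(2-ethoxyethoxy)epicatechin 3-O-[3,4,5-tris(benzyloxy)benzoate]
Conditions: DCC, 4-(dimethylamino)pyridine, CH2Cl2, rt
Reagents that add atoms: none
Why: Steglich esterification of the only free hydroxyl group, with the C3–O bond untouched.

Step 7
Reactants: 9 8-bromo-5,7,3',4'-tetra-O-benzyl-4β-(2-ethoxyethoxy)epicatechin 3-O-[3,4,5-tris(benzyloxy)benzoate]; 3 3,5,7,3',4'-penta-O-benzyl-(+)-catechin (2 equiv)
Product: 10 [8-bromo-tetra-O-benzylepicatechin 3-O-(tri-O-benzylgallate)]-(4β→8)-penta-O-benzylcatechin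
Conditions: TMSOTf (0.3 equiv), CH2Cl2, −78 to −30 °C
Reagents that add atoms: none
Why: Lewis-acid Friedel–Crafts flavanylation, in which the C4 cation bridged by the 3-O-acyl group is attacked anti (4β, 3,4-trans) by C8 of 3, its most nucleophilic carbon, while the 8-bromine keeps 9 from condensing with itself.

Step 8
Reactants: 10 [8-bromo-tetra-O-benzylepicatechin 3-O-(tri-O-benzylgallate)]-(4β→8)-penta-O-benzylcatechin
Product: 11 [8-bromo-tetra-O-benzylepicatechin 3-O-(tri-O-benzylgallate)]-(4β→8)-6-bromo-penta-O-benzylcatechin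
Conditions: NBS (1.0 equiv), CH2Cl2, −78 to −40 °C
Reagents that add atoms: N-bromosuccinimide O=C1CCC(=O)N1Br
Why: Electrophilic aromatic bromination picks C6 of the catechin unit (alkyl-substituted ring) over C6 of the middle unit (ring deactivated by its 8-bromine), so the latter stays the only free ring A position.

Step 9
Reactants: 2 5,7,3',4'-tetra-O-benzyl-(+)-catechin
Product: 12 (2R)-5,7-bis(benzyloxy)-2-[3,4-bis(benzyloxy)phenyl]chroman-3-one
Conditions: Dess–Martin periodinane, CH2Cl2, rt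
Reagents that add atoms: none
Why: Dess–Martin oxidation under neutral conditions erases C3 and leaves the enolisable C2 centre configurationally intact.

Step 10
Reactants: 12 (2R)-5,7-bis(benzyloxy)-2-[3,4-bis(benzyloxy)phenyl]chroman-3-one
Product: 14 (2R)-5,7-bis(benzyloxy)-2-[3,4-bis(benzyloxy)phenyl]-4-diazochroman-3-one, via trifluoroacetyl ketone 13 (not isolated)
Conditions: LiN(SiMe3)2, THF, −78 °C; CF3CO2CH2CF3; aq HCl work-up; then MsN3, Et3N, H2O (1 equiv), MeCN, rt
Reagents that add atoms: methanesulfonyl azide CS(=O)(=O)N=[N+]=[N-]; 2,2,2-trifluoroethyl trifluoroacetate O=C(OCC(F)(F)F)C(F)(F)F (its acyl group stays only in 13)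
Why: Detrifluoroacetylative Regitz-type diazo transfer, in which kinetic deprotonation takes the unhindered benzylic CH2-4 and the acidic 1,3-dicarbonyl then needs only Et3N, so C2–H is never exposed to an equilibrating base.

Step 11
Reactants: 14 (2R)-5,7-bis(benzyloxy)-2-[3,4-bis(benzyloxy)phenyl]-4-diazochroman-3-one
Product: 17 methyl (2S,3S)-4,6-bis(benzyloxy)-2-[3,4-bis(benzyloxy)phenyl]-2,3-dihydro-1-benzofuran-3-carboxylate, via ketene 15 (not isolated), via cis ester 16 (not isolated)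
Conditions: hν (365 nm), MeOH–THF, 0 °C; then NaOMe (0.2 equiv), rt
Reagents that add atoms: methanol CO
Why: Photochemical Wolff rearrangement of an s-cis-locked cyclic α-diazoketone moves C2 from C3 to C4 with retention (six- to five-membered ring), methanol adds to the ketene, and methoxide equilibrates the ester-bearing carbon to the more stable 2,3-trans isomer.

Step 12
Reactants: 17 methyl (2S,3S)-4,6-bis(benzyloxy)-2-[3,4-bis(benzyloxy)phenyl]-2,3-dihydro-1-benzofuran-3-carboxylate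
Product: 18 methyl (2S,3S)-4,6-bis(benzyloxy)-2-[3,4-bis(benzyloxy)phenyl]-5,7-dibromo-2,3-dihydro-1-benzofuran-3-carboxylate
Conditions: NBS (2.05 equiv), CH2Cl2, −40 to 0 °C
Reagents that add atoms: N-bromosuccinimide O=C1CCC(=O)N1Br
Why: Electrophilic aromatic bromination fills both free positions of the trioxygenated ring A, which is much more reactive than ring B, so no regiochemical choice is needed and the upper unit can no longer act as a nucleophile.

Step 13
Reactants: 18 methyl (2S,3S)-4,6-bis(benzyloxy)-2-[3,4-bis(benzyloxy)phenyl]-5,7-dibromo-2,3-dihydro-1-benzofuran-3-carboxylate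
Product: 19 (2S,3S)-4,6-bis(benzyloxy)-2-[3,4-bis(benzyloxy)phenyl]-5,7-dibromo-2,3-dihydro-1-benzofuran-3-carbaldehyde
Conditions: i-Bu2AlH (1.1 equiv), toluene, −78 °C; aq sodium potassium tartrate; used at once
Reagents that add atoms: none
Why: Partial ester reduction stops at the tetrahedral aluminate at −78 °C, and the trans aldehyde is the thermodynamic epimer, so its configuration is safe on neutral work-up.

Step 14
Reactants: 8 3,4,5-tris(benzyloxy)benzoic acid
Product: 20 3,4,5-tris(benzyloxy)benzoyl chloride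
Conditions: (COCl)2, N,N-dimethylformamide (cat.), CH2Cl2, 0 °C to rt
Reagents that add atoms: oxalyl chloride O=C(Cl)C(=O)Cl
Why: Standard acid chloride formation through the chloroiminium (Vilsmeier-type) activator.

Step 15
Reactants: 19 (2S,3S)-4,6-bis(benzyloxy)-2-[3,4-bis(benzyloxy)phenyl]-5,7-dibromo-2,3-dihydro-1-benzofuran-3-carbaldehyde; 20 3,4,5-tris(benzyloxy)benzoyl chloride; 11 [8-bromo-tetra-O-benzylepicatechin 3-O-(tri-O-benzylgallate)]-(4β→8)-6-bromo-penta-O-benzylcatechin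
Product: 23 nonadeca-O-benzyl-tetrabromo trimer, via 1-chloroalkyl gallate 21 (not isolated), via acyloxonium ion 22 (not isolated)
Conditions: 19, 20 (1.05 equiv), ZnCl2 (5 mol %), CH2Cl2, −20 to 0 °C; then 11 (0.8 equiv), 2,6-di-tert-butyl-4-methylpyridine, 4 Å MS, AgOTf (1.1 equiv), CH2Cl2–toluene, −78 to −30 °C
Reagents that add atoms: none
Why: Proposed new method: ZnCl2-catalysed addition of 20 to the formyl group gives the 1-chloroalkyl ester 21 (a known aldehyde/acyl chloride addition), AgOTf removes chloride, and in the rotamer that holds C4–H in the nodal plane of the acyloxycarbenium centre C3 and turns the acyloxy group away from ring A, the C2–C4 bond (pushed by O1 and ring B) migrates to C3, a Wagner–Meerwein shift that reverses a pinacol-type ring contraction and whose closest known relatives are the acid-induced aldehyde–ketone rearrangement and semipinacol ring enlargements. No ring is closed by cyclisation here: the five-membered ring O1–C2–C4–C4a–C8a becomes six-membered ring C by insertion of C3 into the C2–C4 bond, and the gallate carbonyl oxygen then closes a transient cis-fused five-membered acyloxonium ring onto C4 (22) by neighbouring-group participation. C2 migrates with retention, as migrating carbons do in 1,2-shifts; C3 is set by the exo rotamer, which from the 2,3-trans aldehyde places O3 cis to ring B; and C4 is set by attack of C6 of 11 anti to the acyloxonium bridge (3,4-trans, 4β), the course known for 3-O-acylflavan-4-yl cations. The driving force is the change from a weakly stabilised acyloxycarbenium ion to a benzylic cation held by O5, O7 and O1. Three selectivities are needed: C2 shift over 1,2-hydride shift from C4 (secured by the rotamer and the donor-loaded C2–C4 bond), a bridged shift over full heterolysis of C2–C4 (low temperature and a weakly polar medium), and C6 of the middle unit as the sole nucleophile (every other phloroglucinol-type CH in 11 and 19 carries bromine, no hydroxyl group is free, and 20 is consumed before 11 is added).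

Step 16
Reactants: 23 nonadeca-O-benzyl-tetrabromo trimer
Product: 24 CNP0112921.1
Conditions: H2 (1 atm), Pd(OH)2/C, Et3N (4.4 equiv), THF–MeOH–H2O, rt; Sephadex LH-20
Reagents that add atoms: none
Why: Catalytic hydrogenolysis cleaves all benzyl ethers and all four aryl C–Br bonds in one operation, Et3N takes up HBr so the acid-labile interflavan bonds are not cleaved, and no stereocentre is involved.

## Compound list

1 | (+)-catechin | Oc1cc(O)c2c(c1)O[C@H](c1ccc(O)c(O)c1)[C@@H](O)C2 | starting material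
2 | 5,7,3',4'-tetra-O-benzyl-(+)-catechin | O(Cc9ccccc9)c1cc(OCc9ccccc9)c2c(c1)O[C@H](c8ccc(OCc9ccccc9)c(OCc9ccccc9)c8)[C@@H](O)C2 | intermediate
3 | 3,5,7,3',4'-penta-O-benzyl-(+)-catechin | O(Cc9ccccc9)c1cc(OCc9ccccc9)c2c(c1)O[C@H](c8ccc(OCc9ccccc9)c(OCc9ccccc9)c8)[C@@H](OCc9ccccc9)C2 | intermediate
4 | (−)-epicatechin | Oc1cc(O)c2c(c1)O[C@H](c1ccc(O)c(O)c1)[C@H](O)C2 | starting material
5 | 5,7,3',4'-tetra-O-benzyl-(−)-epicatechin | O(Cc9ccccc9)c1cc(OCc9ccccc9)c2c(c1)O[C@H](c8ccc(OCc9ccccc9)c(OCc9ccccc9)c8)[C@H](O)C2 | intermediate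
6 | 5,7,3',4'-tetra-O-benzyl-4β-(2-ethoxyethoxy)epicatechin | O(Cc9ccccc9)c1cc(OCc9ccccc9)c2c(c1)O[C@H](c8ccc(OCc9ccccc9)c(OCc9ccccc9)c8)[C@H](O)[C@H]2OCCOCC | intermediate
7 | 8-bromo-5,7,3',4'-tetra-O-benzyl-4β-(2-ethoxyethoxy)epicatechin | O(Cc9ccccc9)c1cc(OCc9ccccc9)c2c(c1Br)O[C@H](c8ccc(OCc9ccccc9)c(OCc9ccccc9)c8)[C@H](O)[C@H]2OCCOCC | intermediate
8 | 3,4,5-tris(benzyloxy)benzoic acid | OC(=O)c1cc(OCc9ccccc9)c(OCc9ccccc9)c(OCc9ccccc9)c1 | starting material
9 | 8-bromo-5,7,3',4'-tetra-O-benzyl-4β-(2-ethoxyethoxy)epicatechin 3-O-[3,4,5-tris(benzyloxy)benzoate] | O(Cc9ccccc9)c1cc(OCc9ccccc9)c2c(c1Br)O[C@H](c8ccc(OCc9ccccc9)c(OCc9ccccc9)c8)[C@H](OC(=O)c8cc(OCc9ccccc9)c(OCc9ccccc9)c(OCc9ccccc9)c8)[C@H]2OCCOCC | intermediate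
10 | [8-bromo-tetra-O-benzylepicatechin 3-O-(tri-O-benzylgallate)]-(4β→8)-penta-O-benzylcatechin | c1c(OCc9ccccc9)c(Br)c2c(c1OCc9ccccc9)[C@H](c3c(OCc9ccccc9)cc(OCc9ccccc9)c4c3O[C@H](c8ccc(OCc9ccccc9)c(OCc9ccccc9)c8)[C@@H](OCc9ccccc9)C4)[C@@H](OC(=O)c8cc(OCc9ccccc9)c(OCc9ccccc9)c(OCc9ccccc9)c8)[C@@H](c8ccc(OCc9ccccc9)c(OCc9ccccc9)c8)O2 | intermediate
11 | [8-bromo-tetra-O-benzylepicatechin 3-O-(tri-O-benzylgallate)]-(4β→8)-6-bromo-penta-O-benzylcatechin | c1c(OCc9ccccc9)c(Br)c2c(c1OCc9ccccc9)[C@H](c3c(OCc9ccccc9)c(Br)c(OCc9ccccc9)c4c3O[C@H](c8ccc(OCc9ccccc9)c(OCc9ccccc9)c8)[C@@H](OCc9ccccc9)C4)[C@@H](OC(=O)c8cc(OCc9ccccc9)c(OCc9ccccc9)c(OCc9ccccc9)c8)[C@@H](c8ccc(OCc9ccccc9)c(OCc9ccccc9)c8)O2 | intermediate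
12 | (2R)-5,7-bis(benzyloxy)-2-[3,4-bis(benzyloxy)phenyl]chroman-3-one | O(Cc9ccccc9)c1cc(OCc9ccccc9)c2c(c1)O[C@H](c8ccc(OCc9ccccc9)c(OCc9ccccc9)c8)C(=O)C2 | intermediate
13 | 4-trifluoroacetyl derivative of 12 (epimers or enol at C4) | O(Cc9ccccc9)c1cc(OCc9ccccc9)c2c(c1)O[C@H](c8ccc(OCc9ccccc9)c(OCc9ccccc9)c8)C(=O)C2C(=O)C(F)(F)F | intermediate
14 | (2R)-5,7-bis(benzyloxy)-2-[3,4-bis(benzyloxy)phenyl]-4-diazochroman-3-one | O(Cc9ccccc9)c1cc(OCc9ccccc9)c2c(c1)O[C@H](c8ccc(OCc9ccccc9)c(OCc9ccccc9)c8)C(=O)C2=[N+]=[N-] | intermediate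
15 | ketene: 2-aryl-4,6-bis(benzyloxy)-3-(oxomethylidene)-2,3-dihydrobenzofuran, C2 as in 14 | O(Cc9ccccc9)c1cc(OCc9ccccc9)c2c(c1)O[C@H](c8ccc(OCc9ccccc9)c(OCc9ccccc9)c8)C2=C=O | intermediate
16 | methyl (2S,3R)-4,6-bis(benzyloxy)-2-[3,4-bis(benzyloxy)phenyl]-2,3-dihydro-1-benzofuran-3-carboxylate (cis) | O(Cc9ccccc9)c1cc(OCc9ccccc9)c2c(c1)O[C@H](c8ccc(OCc9ccccc9)c(OCc9ccccc9)c8)[C@@H]2C(=O)OC | intermediate
17 | methyl (2S,3S)-4,6-bis(benzyloxy)-2-[3,4-bis(benzyloxy)phenyl]-2,3-dihydro-1-benzofuran-3-carboxylate (trans) | O(Cc9ccccc9)c1cc(OCc9ccccc9)c2c(c1)O[C@H](c8ccc(OCc9ccccc9)c(OCc9ccccc9)c8)[C@H]2C(=O)OC | intermediate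
18 | methyl (2S,3S)-4,6-bis(benzyloxy)-2-[3,4-bis(benzyloxy)phenyl]-5,7-dibromo-2,3-dihydro-1-benzofuran-3-carboxylate | O(Cc9ccccc9)c1c(Br)c(OCc9ccccc9)c2c(c1Br)O[C@H](c8ccc(OCc9ccccc9)c(OCc9ccccc9)c8)[C@H]2C(=O)OC | intermediate
19 | (2S,3S)-4,6-bis(benzyloxy)-2-[3,4-bis(benzyloxy)phenyl]-5,7-dibromo-2,3-dihydro-1-benzofuran-3-carbaldehyde | O(Cc9ccccc9)c1c(Br)c(OCc9ccccc9)c2c(c1Br)O[C@H](c8ccc(OCc9ccccc9)c(OCc9ccccc9)c8)[C@H]2C=O | intermediate
20 | 3,4,5-tris(benzyloxy)benzoyl chloride | ClC(=O)c1cc(OCc9ccccc9)c(OCc9ccccc9)c(OCc9ccccc9)c1 | intermediate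
21 | 1-chloroalkyl gallate: chloro[(2S,3S)-2-aryl-4,6-bis(benzyloxy)-5,7-dibromo-2,3-dihydrobenzofuran-3-yl]methyl 3,4,5-tris(benzyloxy)benzoate (both epimers at the CHCl carbon) | O(Cc9ccccc9)c1c(Br)c(OCc9ccccc9)c2c(c1Br)O[C@H](c8ccc(OCc9ccccc9)c(OCc9ccccc9)c8)[C@H]2C(Cl)OC(=O)c8cc(OCc9ccccc9)c(OCc9ccccc9)c(OCc9ccccc9)c8 | intermediate
22 | ring-enlarged 3,4-cis-fused 2-aryl-1,3-dioxolan-2-ylium (acyloxonium) ion of 6,8-dibromo-tetra-O-benzylepicatechin | O(Cc9ccccc9)c1c(Br)c(OCc9ccccc9)c2c(c1Br)O[C@H](c8ccc(OCc9ccccc9)c(OCc9ccccc9)c8)[C@@H]3OC(c8cc(OCc9ccccc9)c(OCc9ccccc9)c(OCc9ccccc9)c8)=[O+][C@H]23 | intermediate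
23 | nonadeca-O-benzyl-tetrabromo trimer | O=C(O[C@@H]1[C@@H](c2c(OCc9ccccc9)c(Br)c3c(c2OCc9ccccc9)[C@H](c4c(OCc9ccccc9)c(Br)c(OCc9ccccc9)c5c4O[C@H](c8ccc(OCc9ccccc9)c(OCc9ccccc9)c8)[C@@H](OCc9ccccc9)C5)[C@@H](OC(=O)c8cc(OCc9ccccc9)c(OCc9ccccc9)c(OCc9ccccc9)c8)[C@@H](c8ccc(OCc9ccccc9)c(OCc9ccccc9)c8)O3)c2c(OCc9ccccc9)c(Br)c(OCc9ccccc9)c(Br)c2O[C@@H]1c1ccc(OCc9ccccc9)c(OCc9ccccc9)c1)c1cc(OCc9ccccc9)c(OCc9ccccc9)c(OCc9ccccc9)c1 | intermediate
24 | CNP0112921.1 | O=C(O[C@@H]1[C@@H](c2c(O)cc3c(c2O)[C@H](c2c(O)cc(O)c4c2O[C@H](c2ccc(O)c(O)c2)[C@@H](O)C4)[C@@H](OC(=O)c2cc(O)c(O)c(O)c2)[C@@H](c2ccc(O)c(O)c2)O3)c2c(O)cc(O)cc2O[C@@H]1c1ccc(O)c(O)c1)c1cc(O)c(O)c(O)c1 | target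

Total step count: 16. Longest linear sequence: 8 steps (1→2→12→14→17→18→19→23→24, and equally 4→5→6→7→9→10→11→23→24).

## Steps most likely to fail

**Step 15.** Four processes could divert it.
- A 1,2-hydride shift from C4 to the acyloxycarbenium carbon, followed by loss of H-2, would aromatise the five-membered ring to a benzofuran.
- Complete heterolysis of the C2–C4 bond to an open oxocarbenium/enol-ester pair would erode the configuration at C2 and favour 2,3-trans reclosure.
- Loss of H-3 from the ring-enlarged cation is possible.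
- Attack by the bromine-deactivated, flanked C6 of 11 may be slow.

The fallback uses known chemistry only and gives up the ring enlargement. It sets out from 6. Bromination with NBS (2 equiv) gives 6,8-dibromo-tetra-O-benzyl-4β-(2-ethoxyethoxy)epicatechin F1. Steglich esterification with 8 gives its 3-O-[3,4,5-tris(benzyloxy)benzoate] F2. TMSOTf-promoted Friedel–Crafts flavanylation of 11 with F2 returns to the route at 23.

**Step 11.** O–H insertion of methanol or C–H insertion into the peri 5-O-benzyl group could compete with ring contraction. During the methoxide equilibration the ester enolate could expel the phenoxide and open the ring. The fallback avoids carbene chemistry and sets out from 12. Trimethyl orthoformate and TsOH give the methyl enol ether (2R)-5,7-bis(benzyloxy)-2-[3,4-bis(benzyloxy)phenyl]-3-methoxy-2H-chromene F3. PhI(OAc)2 in MeOH–HC(OMe)3 with catalytic H2SO4 attacks C4, and the ketal carbon passes C2 to C4 as iodobenzene leaves (oxidative ring contraction of a cyclic enol ether). Equilibration with DBU returns to the route at 17.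

**Step 10.** Enolisation toward C2 would erode the only stereocentre, and trifluoroacetylation of the hindered enolate may be incomplete. The fallback avoids strong base and sets out from 12. Nitrosation at CH2-4 with butyl nitrite and HCl gives the α-oximino ketone (2R)-5,7-bis(benzyloxy)-2-[3,4-bis(benzyloxy)phenyl]-4-(hydroxyimino)chroman-3-one F4. The Forster reaction of F4 with chloramine returns to the route at 14.

## Further compounds

F1 | step 15 | 6,8-dibromo-5,7,3',4'-tetra-O-benzyl-4β-(2-ethoxyethoxy)epicatechin | O(Cc9ccccc9)c1c(Br)c(OCc9ccccc9)c2c(c1Br)O[C@H](c8ccc(OCc9ccccc9)c(OCc9ccccc9)c8)[C@H](O)[C@H]2OCCOCC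
F2 | step 15 | 6,8-dibromo-5,7,3',4'-tetra-O-benzyl-4β-(2-ethoxyethoxy)epicatechin 3-O-[3,4,5-tris(benzyloxy)benzoate] | O(Cc9ccccc9)c1c(Br)c(OCc9ccccc9)c2c(c1Br)O[C@H](c8ccc(OCc9ccccc9)c(OCc9ccccc9)c8)[C@H](OC(=O)c8cc(OCc9ccccc9)c(OCc9ccccc9)c(OCc9ccccc9)c8)[C@H]2OCCOCC
F3 | step 11 | (2R)-5,7-bis(benzyloxy)-2-[3,4-bis(benzyloxy)phenyl]-3-methoxy-2H-chromene | O(Cc9ccccc9)c1cc(OCc9ccccc9)c2c(c1)O[C@H](c8ccc(OCc9ccccc9)c(OCc9ccccc9)c8)C(OC)=C2
F4 | step 10 | (2R)-5,7-bis(benzyloxy)-2-[3,4-bis(benzyloxy)phenyl]-4-(hydroxyimino)chroman-3-one | O(Cc9ccccc9)c1cc(OCc9ccccc9)c2c(c1)O[C@H](c8ccc(OCc9ccccc9)c(OCc9ccccc9)c8)C(=O)C2=NO
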